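**Retrosynthetic overview** (germacrane numbering, C1–C15)
1. C15–OH is installed last by allylic C–H hydroxylation of the C4 methyl group of macrocycle 22.
2. Ring B (the ten-membered carbocycle) is closed second, at C1=C10, by ring-closing metathesis of a 2-alkylacrolein with a terminal vinyl group (21).
3. The C8 ester is formed by invertive Mitsunobu C–O coupling of carbinol 17 with (S)-2-methylbutanoic acid; C7–C8 comes from an indium Barbier reaction of bromobutenolide 13 with 4,4-dimethoxybutanal.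
4. Key step: ring A (the lactone) is formed first, by a catalytic enantioselective 1,4-bromolactonisation of trienoic acid 12 that makes the C6–O bond, sets C6 and delivers the allylic bromide.
5. Acid 12 comes from Z-enal 7 (propyne carbocupration, formylation) and allylic phosphonate 10 by Horner–Wadsworth–Emmons olefination.

Assumption: the pseudo-enantiomer of the catalyst that favours the 5R lactone is fixed in a first screen, and step 5 is written for it.
Assumption: the Barbier reaction (step 7) is taken to follow the closed chair model and give the anti (1S) carbinol; the fallback for step 8 covers the other outcome.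

**Route**

Step 1
Reactants: 1 but-3-enylmagnesium bromide; 2 propyne
Product: 5 (1Z)-1-iodo-2-methylhexa-1,5-diene, via but-3-enylcopper 3 (not isolated), via [(1Z)-2-methylhexa-1,5-dien-1-yl]copper 4 (not isolated)
Conditions: CuBr·SMe2 (1.0 equiv), Et2O–Me2S, −45 °C; 2 (excess), −25 °C; then I2, THF, −40 to 0 °C
Reagents that add atoms: iodine, II
Why: Normant syn-carbocupration of propyne puts the butenyl group and copper cis on the new trisubstituted alkene, and iodinolysis with retention gives the Z iodide that fixes the C4=C5 geometry of the target.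

Step 2
Reactants: 5 (1Z)-1-iodo-2-methylhexa-1,5-diene
Product: 7 (2Z)-3-methylhepta-2,6-dienal, via [(1Z)-2-methylhexa-1,5-dien-1-yl]lithium 6 (not isolated)
Conditions: t-BuLi (2.1 equiv), Et2O, −78 °C; DMF, −78 to 0 °C; H2O
Reagents that add atoms: N,N-dimethylformamide, CN(C)C=O
Why: Lithium–iodine exchange and Bouveault formylation of the alkenyllithium both proceed with retention of alkene geometry.

Step 3
Reactants: 8 ethyl 2-(bromomethyl)prop-2-enoate; 9 triethyl phosphite
Product: 10 ethyl 2-[(diethoxyphosphoryl)methyl]prop-2-enoate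
Conditions: neat, 110 °C, EtBr distilled off
Reagents that add atoms: none
Why: Michaelis–Arbuzov reaction of a reactive allylic bromide; SN2 and SN2′ attack give the same phosphonate.

Step 4
Reactants: 7 (2Z)-3-methylhepta-2,6-dienal; 10 ethyl 2-[(diethoxyphosphoryl)methyl]prop-2-enoate
Product: 12 (3E,5Z)-6-methyl-2-methylidenedeca-3,5,9-trienoic acid, via ethyl (3E,5Z)-6-methyl-2-methylidenedeca-3,5,9-trienoate 11 (not isolated)
Conditions: 10, NaH (0.98 equiv), THF, 0 °C; 7, 0 to 23 °C; then LiOH, THF–H2O, 23 °C; aq. HCl to pH 3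
Reagents that add atoms: lithium hydroxide, [Li+].[OH-]
Why: Horner–Wadsworth–Emmons olefination of the allylic phosphonate anion forms the C6=C7 alkene E-selectively without touching the Z alkene, and saponification in the same pot frees the acid.

Step 5
Reactants: 12 (3E,5Z)-6-methyl-2-methylidenedeca-3,5,9-trienoic acid
Product: 13 (5R)-3-(bromomethyl)-5-[(1Z)-2-methylhexa-1,5-dien-1-yl]furan-2(5H)-one
Conditions: NBS (1.05 equiv), quinine or quinidine 9-O-[N-(4-methoxyphenyl)thiocarbamate] (10 mol%; the pseudo-enantiomer that gives 5R), CHCl3–PhMe (1:2), −60 °C, dark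
Reagents that add atoms: N-bromosuccinimide, O=C1CCC(=O)N1Br
Why: Proposed new method: catalytic enantioselective 1,4-bromolactonisation of a 2-carboxy-1,3-diene, in which the quinuclidinium of the catalyst ion-pairs with the carboxylate and its thiocarbamate sulfur relays Br+ to the neighbouring triene terminus C13, giving a pentadienyl cation stabilised at C6/C4 that the carboxylate oxygen captures at C6 from the s-trans conformer (C4 would need a seven-membered ring, the 3E alkene forbids a six-membered ring, and bromonium formation elsewhere is reversible and unproductive), so the C6–O bond, ring A, the C6 stereocentre (face chosen inside the chiral ion pair) and the allylic bromide arise together; the closest known reaction types are amino-thiocarbamate-catalysed enantioselective bromolactonisation of alkenoic acids and catalytic asymmetric 1,4-bromolactonisation of conjugated enynes.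

Step 6
Reactants: 14 methyl 4,4-dimethoxybutanoate
Product: 15 4,4-dimethoxybutanal
Conditions: i-Bu2AlH (1.05 equiv), CH2Cl2, −78 °C; MeOH, aq. potassium sodium tartrate
Reagents that add atoms: none
Why: Low-temperature hydride half-reduction of a methyl ester, stopped at the aldehyde by the stable tetrahedral aluminium hemiacetal.

Step 7
Reactants: 13 (5R)-3-(bromomethyl)-5-[(1Z)-2-methylhexa-1,5-dien-1-yl]furan-2(5H)-one; 15 4,4-dimethoxybutanal
Product: 17 (4R,5R)-4-[(1S)-1-hydroxy-4,4-dimethoxybutyl]-3-methylidene-5-[(1Z)-2-methylhexa-1,5-dien-1-yl]oxolan-2-one, via butenolide allylindium dibromide 16 (not isolated)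
Conditions: In powder (1.5 equiv), DMF, 23 °C; aq. NaHCO3
Reagents that add atoms: none
Why: Indium Barbier allylation through the γ-carbon (C7) anti to the C6 alkenyl group sets C7 trans to C6, and the Zimmerman–Traxler chair with the ring-fixed E-type allyl unit and an equatorial aldehyde chain gives the anti (1S) carbinol, the C8 epimer needed for step 8.

Step 8
Reactants: 17 (4R,5R)-4-[(1S)-1-hydroxy-4,4-dimethoxybutyl]-3-methylidene-5-[(1Z)-2-methylhexa-1,5-dien-1-yl]oxolan-2-one; 18 (2S)-2-methylbutanoic acid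
Product: 19 (1R)-4,4-dimethoxy-1-[(2R,3R)-4-methylidene-2-[(1Z)-2-methylhexa-1,5-dien-1-yl]-5-oxooxolan-3-yl]butyl (2S)-2-methylbutanoate
Conditions: PPh3 (1.5 equiv), DIAD (1.5 equiv), PhMe, 0 °C (betaine pre-formed); then 17 and 18, 0 to 23 °C
Reagents that add atoms: none
Why: Mitsunobu esterification forms the C8–O bond by SN2 displacement with inversion, turning the 1S carbinol into the 8R ester, while the side-chain stereocentre comes unchanged from 18.

Step 9
Reactants: 19 (1R)-4,4-dimethoxy-1-[(2R,3R)-4-methylidene-2-[(1Z)-2-methylhexa-1,5-dien-1-yl]-5-oxooxolan-3-yl]butyl (2S)-2-methylbutanoate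
Product: 21 (1R)-3-formyl-1-[(2R,3R)-4-methylidene-2-[(1Z)-2-methylhexa-1,5-dien-1-yl]-5-oxooxolan-3-yl]but-3-en-1-yl (2S)-2-methylbutanoate, via 4-oxobutyl ester 20 (not isolated)
Conditions: Amberlyst-15, acetone–H2O (10:1), 23 °C; filter; then 37% aq. HCHO, pyrrolidine (10 mol%), EtCO2H (10 mol%), i-PrOH, 45 °C
Reagents that add atoms: water, O; formaldehyde, C=O
Why: Mild acetal hydrolysis followed by amine-catalysed Mannich-type α-methylenation of the aldehyde gives the 2-alkylacrolein without affecting any stereocentre.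

Step 10
Reactants: 21 (1R)-3-formyl-1-[(2R,3R)-4-methylidene-2-[(1Z)-2-methylhexa-1,5-dien-1-yl]-5-oxooxolan-3-yl]but-3-en-1-yl (2S)-2-methylbutanoate
Product: 22 (3aR,4R,6E,10Z,11aR)-6-formyl-10-methyl-3-methylidene-2-oxo-2,3,3a,4,5,8,9,11a-octahydrocyclodeca[b]furan-4-yl (2S)-2-methylbutanoate
Conditions: second-generation Hoveyda–Grubbs catalyst RuCl2(H2IMes)(=CH-C6H4-2-O-i-Pr) (15 mol%), PhMe (1 mM), 80 °C, Ar sparge
Reagents that add atoms: none
Why: Ring-closing metathesis in which the carbene loads on the terminal vinyl group and closes on the 2-alkylacrolein; the ten-membered ring forces C2 and C9 cis, which is also the preferred E-enal (CHO trans to C2), and the Z C4=C5 alkene and trans-lactone pre-organise the chain.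

Step 11
Reactants: 22 (3aR,4R,6E,10Z,11aR)-6-formyl-10-methyl-3-methylidene-2-oxo-2,3,3a,4,5,8,9,11a-octahydrocyclodeca[b]furan-4-yl (2S)-2-methylbutanoate
Product: 23 (3aR,4R,6E,10E,11aR)-6-formyl-10-(hydroxymethyl)-3-methylidene-2-oxo-2,3,3a,4,5,8,9,11a-octahydrocyclodeca[b]furan-4-yl (2S)-2-methylbutanoate
Conditions: SeO2 (0.3 equiv), t-BuOOH (2.5 equiv), CH2Cl2, 23 °C
Reagents that add atoms: tert-butyl hydroperoxide, CC(C)(C)OO (oxygen relayed through catalytic selenium dioxide, O=[Se]=O)
Why: SeO2 allylic oxidation (ene reaction then [2,3]-sigmatropic shift) hydroxylates the methyl group of the only electron-rich alkene (C4=C5), and the [2,3] step returns the alkene with CH2OH trans to C6 as in the target.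

**Compound list**
1 | but-3-enylmagnesium bromide | C=CCC[Mg]Br | starting material
2 | propyne | CC#C | starting material
3 | but-3-enylcopper | C=CCC[Cu] | intermediate
4 | [(1Z)-2-methylhexa-1,5-dien-1-yl]copper | [Cu]/C=C(/C)CCC=C | intermediate
5 | (1Z)-1-iodo-2-methylhexa-1,5-diene | I/C=C(/C)CCC=C | intermediate
6 | [(1Z)-2-methylhexa-1,5-dien-1-yl]lithium | [Li]/C=C(/C)CCC=C | intermediate
7 | (2Z)-3-methylhepta-2,6-dienal | O=C/C=C(/C)CCC=C | intermediate
8 | ethyl 2-(bromomethyl)prop-2-enoate | C=C(CBr)C(=O)OCC | starting material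
9 | triethyl phosphite | CCOP(OCC)OCC | starting material
10 | ethyl 2-[(diethoxyphosphoryl)methyl]prop-2-enoate | C=C(CP(=O)(OCC)OCC)C(=O)OCC | intermediate
11 | ethyl (3E,5Z)-6-methyl-2-methylidenedeca-3,5,9-trienoate | C=C(C(=O)OCC)/C=C/C=C(/C)CCC=C | intermediate
12 | (3E,5Z)-6-methyl-2-methylidenedeca-3,5,9-trienoic acid | C=C(C(=O)O)/C=C/C=C(/C)CCC=C | intermediate
13 | (5R)-3-(bromomethyl)-5-[(1Z)-2-methylhexa-1,5-dien-1-yl]furan-2(5H)-one | BrCC1=C[C@@H](/C=C(/C)CCC=C)OC1=O | intermediate
14 | methyl 4,4-dimethoxybutanoate | COC(=O)CCC(OC)OC | starting material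
15 | 4,4-dimethoxybutanal | O=CCCC(OC)OC | intermediate
16 | {[(5R)-5-[(1Z)-2-methylhexa-1,5-dien-1-yl]-2-oxo-2,5-dihydrofuran-3-yl]methyl}indium dibromide | Br[In](Br)CC1=C[C@@H](/C=C(/C)CCC=C)OC1=O | intermediate
17 | (4R,5R)-4-[(1S)-1-hydroxy-4,4-dimethoxybutyl]-3-methylidene-5-[(1Z)-2-methylhexa-1,5-dien-1-yl]oxolan-2-one | C=C1C(=O)O[C@H](/C=C(/C)CCC=C)[C@H]1[C@@H](O)CCC(OC)OC | intermediate
18 | (2S)-2-methylbutanoic acid | CC[C@H](C)C(=O)O | starting material
19 | (1R)-4,4-dimethoxy-1-[(2R,3R)-4-methylidene-2-[(1Z)-2-methylhexa-1,5-dien-1-yl]-5-oxooxolan-3-yl]butyl (2S)-2-methylbutanoate | C=C1C(=O)O[C@H](/C=C(/C)CCC=C)[C@H]1[C@H](OC(=O)[C@@H](C)CC)CCC(OC)OC | intermediate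
20 | (1R)-1-[(2R,3R)-4-methylidene-2-[(1Z)-2-methylhexa-1,5-dien-1-yl]-5-oxooxolan-3-yl]-4-oxobutyl (2S)-2-methylbutanoate | C=C1C(=O)O[C@H](/C=C(/C)CCC=C)[C@H]1[C@H](OC(=O)[C@@H](C)CC)CCC=O | intermediate
21 | (1R)-3-formyl-1-[(2R,3R)-4-methylidene-2-[(1Z)-2-methylhexa-1,5-dien-1-yl]-5-oxooxolan-3-yl]but-3-en-1-yl (2S)-2-methylbutanoate | C=C1C(=O)O[C@H](/C=C(/C)CCC=C)[C@H]1[C@H](OC(=O)[C@@H](C)CC)CC(=C)C=O | intermediate
22 | (3aR,4R,6E,10Z,11aR)-6-formyl-10-methyl-3-methylidene-2-oxo-2,3,3a,4,5,8,9,11a-octahydrocyclodeca[b]furan-4-yl (2S)-2-methylbutanoate | C=C1C(=O)O[C@@H]2/C=C(/C)CC/C=C(/C=O)C[C@@H](OC(=O)[C@@H](C)CC)[C@@H]12 | intermediate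
23 | (3aR,4R,6E,10E,11aR)-6-formyl-10-(hydroxymethyl)-3-methylidene-2-oxo-2,3,3a,4,5,8,9,11a-octahydrocyclodeca[b]furan-4-yl (2S)-2-methylbutanoate | C=C1C(=O)O[C@@H]2/C=C(/CO)CC/C=C(/C=O)C[C@@H](OC(=O)[C@@H](C)CC)[C@@H]12 | target

**Count and risks**
Total steps: 11. Longest linear sequence: 9 (steps 1, 2, 4, 5, 7, 8, 9, 10, 11).

The three steps most likely to fail are steps 5, 8 and 10.

Step 5 (proposed new bromolactonisation; risks are Br+ regiochemistry on the triene and enantiocontrol at C6). The fallback uses known chemistry, sets out from 7 and comes back at 13. Zinc–ProPhenol asymmetric alkynylation of 7 with methyl propiolate (Me2Zn, (S,S)-ProPhenol or its enantiomer, whichever adds to the Si face) gives methyl (4R,5Z)-4-hydroxy-6-methyldeca-5,9-dien-2-ynoate F1. Semi-hydrogenation over Pd/CaCO3 poisoned with Pb(OAc)2 and quinoline, with spontaneous lactonisation of the Z-enoate, gives (5S)-5-[(1Z)-2-methylhexa-1,5-dien-1-yl]furan-2(5H)-one F2 (same spatial arrangement; the descriptor changes by priority only). Morita–Baylis–Hillman hydroxymethylation (aq. HCHO, imidazole) gives (5R)-3-(hydroxymethyl)-5-[(1Z)-2-methylhexa-1,5-dien-1-yl]furan-2(5H)-one F3, and Appel bromination (CBr4, PPh3) gives 13.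

Step 8 (Mitsunobu at a hindered carbinol next to the allylic C7–H; elimination is the main risk, and the step would give the wrong epimer if the Barbier adduct turned out syn). The fallback sets out from 17 and comes back at 19. Buffered Dess–Martin oxidation gives (4S,5R)-4-(4,4-dimethoxybutanoyl)-3-methylidene-5-[(1Z)-2-methylhexa-1,5-dien-1-yl]oxolan-2-one F4, used at once. Reagent-controlled reduction with (S)-Me-CBS oxazaborolidine and catecholborane at −78 °C gives (4R,5R)-4-[(1R)-1-hydroxy-4,4-dimethoxybutyl]-3-methylidene-5-[(1Z)-2-methylhexa-1,5-dien-1-yl]oxolan-2-one F5. Steglich esterification of F5 with 18 (DCC, DMAP), with retention, gives 19. A syn Barbier adduct would itself be F5 and would enter at the esterification.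

Step 10 (ten-membered ring closure onto an electron-poor 1,1-disubstituted alkene; risks are oligomerisation and competing closure onto the methylene lactone). The fallback moves the ring closure to the allylic-alcohol oxidation level, sets out from 21 and comes back at 22. Luche reduction (NaBH4, CeCl3·7H2O, MeOH, −78 °C) gives (1R)-3-(hydroxymethyl)-1-[(2R,3R)-4-methylidene-2-[(1Z)-2-methylhexa-1,5-dien-1-yl]-5-oxooxolan-3-yl]but-3-en-1-yl (2S)-2-methylbutanoate F6. Hydroxyl-assisted ring-closing metathesis with second-generation Grubbs catalyst RuCl2(H2IMes)(PCy3)(=CHPh) gives (3aR,4R,6E,10Z,11aR)-6-(hydroxymethyl)-10-methyl-3-methylidene-2-oxo-2,3,3a,4,5,8,9,11a-octahydrocyclodeca[b]furan-4-yl (2S)-2-methylbutanoate F7. MnO2 oxidation of the allylic alcohol gives 22.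

**Further compounds**
F1 | step 5 | methyl (4R,5Z)-4-hydroxy-6-methyldeca-5,9-dien-2-ynoate | COC(=O)C#C[C@H](O)/C=C(/C)CCC=C
F2 | step 5 | (5S)-5-[(1Z)-2-methylhexa-1,5-dien-1-yl]furan-2(5H)-one | O=C1C=C[C@@H](/C=C(/C)CCC=C)O1
F3 | step 5 | (5R)-3-(hydroxymethyl)-5-[(1Z)-2-methylhexa-1,5-dien-1-yl]furan-2(5H)-one | OCC1=C[C@@H](/C=C(/C)CCC=C)OC1=O
F4 | step 8 | (4S,5R)-4-(4,4-dimethoxybutanoyl)-3-methylidene-5-[(1Z)-2-methylhexa-1,5-dien-1-yl]oxolan-2-one | C=C1C(=O)O[C@H](/C=C(/C)CCC=C)[C@H]1C(=O)CCC(OC)OC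
F5 | step 8 | (4R,5R)-4-[(1R)-1-hydroxy-4,4-dimethoxybutyl]-3-methylidene-5-[(1Z)-2-methylhexa-1,5-dien-1-yl]oxolan-2-one | C=C1C(=O)O[C@H](/C=C(/C)CCC=C)[C@H]1[C@H](O)CCC(OC)OC
F6 | step 10 | (1R)-3-(hydroxymethyl)-1-[(2R,3R)-4-methylidene-2-[(1Z)-2-methylhexa-1,5-dien-1-yl]-5-oxooxolan-3-yl]but-3-en-1-yl (2S)-2-methylbutanoate | C=C1C(=O)O[C@H](/C=C(/C)CCC=C)[C@H]1[C@H](OC(=O)[C@@H](C)CC)CC(=C)CO
F7 | step 10 | (3aR,4R,6E,10Z,11aR)-6-(hydroxymethyl)-10-methyl-3-methylidene-2-oxo-2,3,3a,4,5,8,9,11a-octahydrocyclodeca[b]furan-4-yl (2S)-2-methylbutanoate | C=C1C(=O)O[C@@H]2/C=C(/C)CC/C=C(/CO)C[C@@H](OC(=O)[C@@H](C)CC)[C@@H]12
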